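## Retrosynthetic overview

1. 14 ⇒ 13: the 4,5-trans-diol comes from water opening a 4β,5β-oxirane at allylic C5. This is the last presumed biosynthetic event.
2. 13 ⇒ 11: the second oxirane comes from C3–OH-directed epoxidation of a trans-2,3-dioxygenated cyclohexadiene. C3 is acetylated before the diol exists, so no protecting group is needed.
3. 11 ⇒ 8: C2–OBz and C3–OH come from one vinylogous (SN2'') opening of the meta,para-arene oxide by benzoate, the way water turns chorismate into isochorismate. CHO is a traceless activator, and the racemising oxide allows a dynamic kinetic resolution.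
4. 8 ⇒ 1: the first oxirane comes from dearomative epoxidation of a benzyl ester. The carbocycle is the arene ring itself and is never built.
5. Ring order: temporary urazole bridge on → oxirane one → bridge off → oxirane one opened → oxirane two → oxirane two opened.

**Locants used throughout:** C1 carries the CH2O group, C2 the ring OBz, C3 the OAc, C4 and C5 the OH groups, and C6 is the vinylic CH. β is the face of the C3 and C4 oxygens and α is the face of the C2 and C5 oxygens.

**Assumption:** the cinchona-derived primary amine of step 4 is taken to be the pseudoenantiomer that exposes the α face of C2 and so gives the (5S,6S) series.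

## Route

Step 1
Reactants: 1 benzyl acetate; 2 4-methyl-1,2,4-triazoline-3,5-dione (MTAD)
Product: 4 (±)-urazole-bridged 3,4-epoxide (N–N bridge across C2/C5; oxirane on C3–C4 anti to it; C1=C6 keeps CH2OAc), via arenophile cycloadduct 3 (not isolated)
Conditions: 1 (2 equiv), 2, CH2Cl2, white LEDs, −78 °C; then TFDO (solution in CF3COCH3), −78 to −40 °C
Reagents that add atoms: methyl(trifluoromethyl)dioxirane (TFDO), CC1(OO1)C(F)(F)F
Why: Visible-light para-[4+2] cycloaddition of the arenophile across C2 and C5 leaves the substituent on an alkene carbon and isolates two olefins, and the electrophilic dioxirane then epoxidises the unsubstituted, less hindered C3=C4 bond anti to the urazole, which is a known arenophile-mediated dearomative epoxidation and the chemical counterpart of the arene monooxygenase step; 4 is racemic and its relative configuration is erased in step 2.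

Step 2
Reactants: 4 (±)-urazole-bridged 3,4-epoxide
Product: 7 (±)-(7-oxabicyclo[4.1.0]hepta-2,4-dien-3-yl)methanol (the 3,4-arene oxide of benzyl alcohol; valence tautomer oxepin-4-ylmethanol), via bicyclic hydrazine 5 (not isolated), via bicyclic diazene 6 (not isolated)
Conditions: KOH, i-PrOH, 40 °C; then pH 8 buffer, CuCl2 (10 mol %), O2, 0 °C; Et2O extraction, dried over K2CO3
Reagents that add atoms: none
Why: Base hydrolysis of the urazole (and of the acetate) gives the cyclic hydrazine, copper-catalysed aerobic oxidation gives the diazene, and this loses N2 in a spontaneous retro-Diels–Alder reaction under non-acidic conditions that an arene oxide survives; 7 is a configurationally labile racemate because of the benzene oxide–oxepine valence tautomerism, so no stereocentre has to be controlled here.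

Step 3
Reactants: 7 (±)-(7-oxabicyclo[4.1.0]hepta-2,4-dien-3-yl)methanol
Product: 8 (±)-7-oxabicyclo[4.1.0]hepta-2,4-diene-3-carbaldehyde (3,4-arene oxide of benzaldehyde)
Conditions: MnO2 (15 equiv), K2CO3, CH2Cl2, 0 °C to rt
Reagents that add atoms: none
Why: Heterogeneous MnO2 oxidation of the dienylic primary alcohol is neutral and stops at the aldehyde, the formyl group both stabilises the arene oxide against acid-induced aromatisation and makes C2 a Michael acceptor position, and no stereocentre is fixed because 8 still racemises through oxepine-4-carbaldehyde.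

Step 4
Reactants: 8 (±)-7-oxabicyclo[4.1.0]hepta-2,4-diene-3-carbaldehyde
Product: 10 (1S,6S)-6-hydroxy-2-(hydroxymethyl)cyclohexa-2,4-dien-1-yl benzoate, via dienal 9 (not isolated)
Conditions: 9-amino-9-deoxy-epi-quinidine or 9-amino-9-deoxy-epi-quinine (20 mol %, pseudoenantiomer giving the (1S,6S) product), PhCO2H (3 equiv), H2O (2 equiv), toluene, 0 °C; then MeOH, CeCl3·7H2O, NaBH4, −60 °C
Reagents that add atoms: benzoic acid, O=C(O)c1ccccc1
Why: Proposed new method: condensation of the primary amine with 8 gives a dienyl iminium ion whose β-carbon C2 is attacked by benzoate anti to the neighbouring oxirane oxygen, the resulting dienamine pushes electrons through C1=C6 and C5=C4 to break the C4–O bond (a vinylogous E1cB, formally an SN2'' opening), and because 8 racemises rapidly through its oxepine while the chiral iminium exposes only one face of C2 the whole pool funnels into the trans (5S,6S) product in a dynamic kinetic resolution that sets C2 and C3 together, the closest known reaction types being the base-mediated trans conjugate opening of 4-carboalkoxybenzene oxides by N-nucleophiles and the cinchona-primary-amine-catalysed oxa-Michael addition of peroxide to α-branched enals, while the Luche reduction in the same flask removes the aldehyde before it can promote loss of benzoic acid and aromatisation.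

Step 5
Reactants: 10 (1S,6S)-6-hydroxy-2-(hydroxymethyl)cyclohexa-2,4-dien-1-yl benzoate
Product: 11 [(5S,6S)-6-(benzoyloxy)-5-hydroxycyclohexa-1,3-dien-1-yl]methyl benzoate
Conditions: BzCl (1.05 equiv), 2,4,6-collidine, CH2Cl2, −78 to −30 °C
Reagents that add atoms: benzoyl chloride, O=C(Cl)c1ccccc1
Why: Kinetically controlled acylation picks the unhindered primary allylic alcohol over the secondary C3–OH at low temperature with a weak base that does not trigger benzoate migration, and no stereocentre is touched.

Step 6
Reactants: 11 [(5S,6S)-6-(benzoyloxy)-5-hydroxycyclohexa-1,3-dien-1-yl]methyl benzoate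
Product: 12 [(1S,4S,5R,6R)-4-(benzoyloxy)-5-hydroxy-7-oxabicyclo[4.1.0]hept-2-en-3-yl]methyl benzoate (4β,5β-oxirane cis to C3–OH)
Conditions: VO(acac)2 (5 mol %), t-BuOOH (1.2 equiv, decane), CH2Cl2, 0 °C
Reagents that add atoms: tert-butyl hydroperoxide, CC(C)(C)OO
Why: In this hydroxyl-directed epoxidation the C3 vanadate ester delivers the peroxide oxygen intramolecularly to the adjacent C4=C5 bond on the face of the hydroxyl group, which fixes C4 and C5 relative to C3 and overrides the usual peracid preference for C1=C6, whose allylic oxygens are all esters.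

Step 7
Reactants: 12 epoxy alcohol
Product: 13 [(1S,4S,5R,6S)-5-acetoxy-4-(benzoyloxy)-7-oxabicyclo[4.1.0]hept-2-en-3-yl]methyl benzoate
Conditions: Ac2O, pyridine, DMAP (cat.), CH2Cl2, 0 °C
Reagents that add atoms: acetic anhydride, CC(=O)OC(C)=O
Why: DMAP-catalysed acetylation of the only free hydroxyl is done while C4 and C5 are still tied up in the oxirane, so the three contiguous oxygens never have to be told apart, and all stereocentres are unchanged.

Step 8
Reactants: 13 epoxy acetate
Product: 14 [(3R,4S,5S,6S)-5-acetoxy-6-(benzoyloxy)-3,4-dihydroxycyclohex-1-en-1-yl]methyl benzoate (target CNP0213675.1)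
Conditions: HClO4 (5 mol %), THF–H2O 3:1, 0 °C
Reagents that add atoms: water, O
Why: Acid-catalysed anti opening of the vinyl oxirane by water at allylic C5 (inversion at C5, retention at C4) gives the 4β,5α trans-diol, attack at C1 being disfavoured by substitution and by two β-acyloxy groups and the cis C3 acetate being unable to reach the back of C4, which reproduces the hydrolytic step presumed to end the biosynthesis.

## Compound list

1 | benzyl acetate | CC(=O)OCc1ccccc1 | starting material
2 | 4-methyl-1,2,4-triazoline-3,5-dione (MTAD) | CN1C(=O)N=NC1=O | starting material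
3 | (±)-MTAD para-cycloadduct of 1, urazole N–N across C2/C5 (one enantiomer drawn) | CC(=O)OCC1=C[C@@H]2C=C[C@H]1N1N2C(=O)N(C)C1=O | intermediate
4 | (±)-3,4-epoxide of 3, oxirane anti to the urazole (one enantiomer drawn) | CC(=O)OCC1=C[C@@H]2[C@@H]3O[C@@H]3[C@H]1N1N2C(=O)N(C)C1=O | intermediate
5 | (±)-bicyclic epoxy hydrazine with free CH2OH | OCC1=C[C@@H]2[C@@H]3O[C@@H]3[C@H]1NN2 | intermediate
6 | (±)-bicyclic epoxy diazene with free CH2OH | OCC1=C[C@@H]2[C@@H]3O[C@@H]3[C@H]1N=N2 | intermediate
7 | (±)-(7-oxabicyclo[4.1.0]hepta-2,4-dien-3-yl)methanol, racemises via the oxepine (3β,4β enantiomer drawn) | OCC1=C[C@H]2O[C@H]2C=C1 | intermediate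
8 | (±)-7-oxabicyclo[4.1.0]hepta-2,4-diene-3-carbaldehyde, racemises via the oxepine (3β,4β enantiomer drawn, the one consumed in step 4) | O=CC1=C[C@H]2O[C@H]2C=C1 | intermediate
9 | (1S,6S)-2-formyl-6-hydroxycyclohexa-2,4-dien-1-yl benzoate | O=CC1=CC=C[C@H](O)[C@H]1OC(=O)c1ccccc1 | intermediate
10 | (1S,6S)-6-hydroxy-2-(hydroxymethyl)cyclohexa-2,4-dien-1-yl benzoate | OCC1=CC=C[C@H](O)[C@H]1OC(=O)c1ccccc1 | intermediate
11 | [(5S,6S)-6-(benzoyloxy)-5-hydroxycyclohexa-1,3-dien-1-yl]methyl benzoate | O=C(OCC1=CC=C[C@H](O)[C@H]1OC(=O)c1ccccc1)c1ccccc1 | intermediate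
12 | [(1S,4S,5R,6R)-4-(benzoyloxy)-5-hydroxy-7-oxabicyclo[4.1.0]hept-2-en-3-yl]methyl benzoate | O=C(OCC1=C[C@@H]2O[C@@H]2[C@H](O)[C@H]1OC(=O)c1ccccc1)c1ccccc1 | intermediate
13 | [(1S,4S,5R,6S)-5-acetoxy-4-(benzoyloxy)-7-oxabicyclo[4.1.0]hept-2-en-3-yl]methyl benzoate | O=C(OCC1=C[C@@H]2O[C@@H]2[C@H](OC(C)=O)[C@H]1OC(=O)c1ccccc1)c1ccccc1 | intermediate
14 | [(3R,4S,5S,6S)-5-acetoxy-6-(benzoyloxy)-3,4-dihydroxycyclohex-1-en-1-yl]methyl benzoate | CC(=O)O[C@H]1[C@@H](O)[C@H](O)C=C(COC(=O)c2ccccc2)[C@@H]1OC(=O)c1ccccc1 | target

## Step count and risks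

Total step count: 8. Longest linear sequence: 8.

**Steps most likely to fail**

Step 4 is a new reaction. Its risks are:
- aromatisation of 8 or 9 to 3-hydroxybenzaldehyde;
- irreversible N-alkylation of the amine catalyst by 8;
- low ee.

The fallback sets out from 8 and comes back at 11. It gives up catalyst control and resolves later. Tetrabutylammonium benzoate and benzoic acid in DMSO at room temperature perform the same conjugate opening as a plain base-type reaction. The Luche reduction and the selective benzoylation are run as above. Everything is now racemic, so 9, 10 and 11 are accompanied by the enantiomeric dienal F1, the enantiomeric diol F2 and the enantiomeric dibenzoate F3. Burkholderia cepacia lipase and vinyl acetate in MTBE then acetylate only the (5R,6R)-alcohol. This is the preference expected from the Kazlauskas rule, with the C2 side as the large group. The product is the (5R,6R)-acetate F4. Unreacted 11 is separated by chromatography and goes on as before.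

Step 8 has three risks:
- leakage to an allyl cation, with syn opening, attack at C1, or capture of C1 by the C7 benzoate;
- acetyl drift from O3 to O4;
- both follow from water being a poor nucleophile.

The fallback sets out from 13 and comes back at 14. It replaces hydrolysis by carboxylate SN2 opening followed by selective solvolysis. Formic acid buffered with sodium formate in THF at 0 °C opens the oxirane at C5 with inversion to give the 5-O-formate F7. Methanolysis with catalytic KHCO3 at 0 °C then removes the formyl group much faster than acetate or benzoate, which releases 14.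

Step 6 also has three risks:
- the sensitive dienol may be oxidised to the dienone and aromatise;
- the vanadium Lewis acid may open the vinyl oxirane;
- C1=C6 may compete for the oxidant.

The fallback sets out from 11 and comes back at 13. It builds the β-oxirane by a halohydrin route without any directing group. 11 is first acetylated (Ac2O, pyridine) to the diene triester F5. NBS in DME–H2O at 0 °C forms the bromonium ion on the less hindered α face of the less deactivated C4=C5 bond, and water enters at allylic C5 from the β face. This gives the 4α-bromo-5β-hydroxy compound, the bromohydrin F6. Ag2O in Et2O closes F6 by backside displacement of bromide to the 4β,5β-oxirane 13.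

## Further compounds

F1 | step 4 | (1R,6R)-2-formyl-6-hydroxycyclohexa-2,4-dien-1-yl benzoate (ent-9) | O=CC1=CC=C[C@@H](O)[C@@H]1OC(=O)c1ccccc1
F2 | step 4 | (1R,6R)-6-hydroxy-2-(hydroxymethyl)cyclohexa-2,4-dien-1-yl benzoate (ent-10) | OCC1=CC=C[C@@H](O)[C@@H]1OC(=O)c1ccccc1
F3 | step 4 | [(5R,6R)-6-(benzoyloxy)-5-hydroxycyclohexa-1,3-dien-1-yl]methyl benzoate (ent-11) | O=C(OCC1=CC=C[C@@H](O)[C@@H]1OC(=O)c1ccccc1)c1ccccc1
F4 | step 4 | [(5R,6R)-5-acetoxy-6-(benzoyloxy)cyclohexa-1,3-dien-1-yl]methyl benzoate | O=C(OCC1=CC=C[C@@H](OC(C)=O)[C@@H]1OC(=O)c1ccccc1)c1ccccc1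
F5 | step 6 | [(5S,6S)-5-acetoxy-6-(benzoyloxy)cyclohexa-1,3-dien-1-yl]methyl benzoate | O=C(OCC1=CC=C[C@H](OC(C)=O)[C@H]1OC(=O)c1ccccc1)c1ccccc1
F6 | step 6 | [(3S,4R,5R,6S)-5-acetoxy-6-(benzoyloxy)-4-bromo-3-hydroxycyclohex-1-en-1-yl]methyl benzoate | O=C(OCC1=C[C@H](O)[C@@H](Br)[C@H](OC(C)=O)[C@H]1OC(=O)c1ccccc1)c1ccccc1
F7 | step 8 | [(3R,4S,5S,6S)-5-acetoxy-6-(benzoyloxy)-3-(formyloxy)-4-hydroxycyclohex-1-en-1-yl]methyl benzoate | O=C(OCC1=C[C@@H](OC=O)[C@H](O)[C@H](OC(C)=O)[C@H]1OC(=O)c1ccccc1)c1ccccc1
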